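Assumption: (R)-2-isopropyloxirane (2) is bought as the single enantiomer. The enol ether geometries of 5 and 6 and the transient sp3 centres of 12 and 22 are of no consequence, because all of them are removed later in the route.

## Analysis of the target

Compound 25 is an isoflavone: a 4H-chromen-4-one (rings A and C) with a 4-hydroxyphenyl group (ring B) at C3. Ring A is fully substituted: a methoxy group at C5, a (2S)-2-hydroxy-3-methylbutyl chain at C6, a free hydroxyl at C7 and a 3-methylbut-2-enyl (prenyl) group at C8. The side-chain carbinol is the only stereocenter, so no relative configuration has to be controlled, but this homobenzylic secondary alcohol must be introduced as the S enantiomer. The sensitive groups are the prenyl alkene, the C5 methyl ether and the two free phenols. The alkene adds the neighbouring C7 hydroxyl under strong acid and rules out hydrogenolysis and electrophilic oxidants; the C5 ether sits peri to the C4 carbonyl and is the first ether lost to Lewis acids. The difficulty is the hexasubstituted ring A: O5 is methylated, O7 is free and O8a is part of the pyranone, and the two carbon substituents at C6 and C8 differ only in that one prenyl unit is hydrated and enantiopure. Substitution chemistry on a phloroglucinol core would therefore have to tell C6 from C8 and O5 from O7. The strategy rests on reading ring A as an acylphloroglucinol. C4–C4a–C5(OMe)–C6 is an acetoacetate-type unit whose enol oxygen is already methylated, and C7–C8–C8a is a prenylmalonyl unit, so the ring can be assembled from two three-carbon pieces with every substituent in place.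

## Retrosynthetic reasoning

Ring C and the protecting groups come off first. Cutting O1–C2 and C2–C3 of 25 removes the single carbon C2 and leads back, through enaminone 24, to the protected aryl benzyl ketone 23. Because O5 carries a methyl group, O8a is the only phenol ortho to the carbonyl, so the forward closure has one possible course. The same acid that closes ring C can also free the three phenols and the carbinol.

Ketone 23 is cut at C3–C4. The forward step is addition of benzylic Grignard reagent 21, made from benzyl chloride 20, to aldehyde 16, followed by oxidation of carbinol 22. The cut is placed at the aldehyde level because the corresponding ester 14 is flanked by two ortho substituents and would not accept a bulky carbon nucleophile cleanly. Aldehyde 16 goes back through benzyl alcohol 15 and ester 14 to the salicylate 13, with both phenols masked so that the electron-rich benzyl alcohol cannot ionize.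

Salicylate 13 is cut at C6–C7 and C4a–C8a. This divides ring A into silyloxydiene 6 and prenylmalonyl dichloride 11:
- Diene 6 supplies the ester carbon (future C4), C4a, C5 with its methyl ether, and C6 with the chiral chain.
- Dichloride 11 supplies C7, C8 with the prenyl group, and C8a.

Any other pair of cuts through ring A would need an unsymmetrical dielectrophile or would separate a carbon from the substituent it has to carry. Here the electrophile is symmetric, so the only demand on the forward reaction is two successive C-acylations, the second one intramolecular through acid chloride 12.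

Diene 6 is the silyl ketene acetal of methoxy enoate 5, which is the O-methyl enol ether of keto ester 4, the silyl ether of hydroxy keto ester 3. Cutting 3 between C4 and C5 gives the dianion of methyl acetoacetate 1 and epoxide 2. The stereocenter is therefore bought and is never a reacting centre in the route.

Dichloride 11 goes back through diacid 10 to malonate 9, the product of alkylating diethyl malonate 7 with prenyl bromide 8. The prenyl group is thus attached to the future C8 before ring A exists.

Benzyl chloride 20 comes from benzyl alcohol 19, from protected aldehyde 18, from 4-hydroxybenzaldehyde 17. The acetal on this phenol is chosen so that all three phenol protecting groups fall in the same final operation.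

## Alternatives that were turned down

Alternative 1: The carbinol C–O bond is traced back to a C–Si bond, and ring A is taken from a 6,8-diprenylated 5,7-dihydroxyisoflavone. In the forward key step the hydrosilyl ether A2, carrying Si–H on O5, would undergo enantioselective intramolecular hydrosilylation of the C6 prenyl alkene under a chiral rhodium catalyst (for example [Rh(cod)2]BF4 with a chiral bisphosphine). This gives the six-membered siloxane A1; Tamao oxidation and methylation of O5 would follow.
- For: the two prenyl groups are distinguished simply by their distance from O5, ring A comes from a symmetric core, and the route would be the shortest of the four.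
- Against: the alkene is trisubstituted and silicon must be delivered to its less substituted carbon with facial control, by a catalyst working next to a chelating C4 carbonyl and a crowded arene. High enantioselectivity for this closure has no secure basis. The aryl silyl ether of a chelated phenol is hydrolytically fragile, and the oxidative Si–C cleavage uses basic peroxide, to which the pyranone C2 is sensitive. The methyl group would then have to go onto the least reactive, chelated phenol beside a new secondary alcohol.
- Comparison: this alternative is stronger on step count. The chosen route offers the configuration from a purchased epoxide and O5 methylated from the first ring A intermediate, and puts its risk in a bond construction and not in an enantioselective step.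

Alternative 2: Four bonds of ring A (C8a–C8, C7–C8, C5–C6, C4a–C5) are cut, so ring A is built last onto an aryl pyranone. Irradiation of diazoketone A4 with siloxyalkyne A5 would give a pyranyl(prenyl)ketene by Wolff rearrangement; (2+2) addition to the ynol ether, four-electron ring opening and six-electron closure would give the isoflavone A3.
- For: it is the most convergent plan, the position of every ring A substituent is fixed by mechanism, and O7 arrives silylated while O5 is free, so the phenols are differentiated without extra steps.
- Against: the carbene from A4 has a CH2 group beside the carbene carbon, so a 1,2-hydrogen shift competes with the Wolff migration. The pyranone and aryl chromophores have photochemistry of their own. A4 and A5 each need a multistep synthesis, and A5 carries the same stereocenter, so no chiral-pool steps are saved. The chelated O5 of A3 would still have to be methylated under forcing conditions.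
- Comparison: this alternative is stronger in convergence and in the number of bonds made in one step. The chosen route uses ground-state ionic chemistry with inexpensive three-carbon pieces and brings the O5 methyl group in with the diene.

Alternative 3: O1–C8a and C4–C4a are cut, so ring C is closed onto a complete ring A aryne. Fluoride would release the C4a–C8a aryne from silyl triflate A7; the enol oxygen of hydroxyacrylate A8 adds at C8a and the aryl anion at C4a attacks the ester, giving the tris(methoxymethyl) ether A6 of the target.
- For: ring C and the ring B attachment are made in one step, and the C5 methoxy group polarizes the aryne so that the oxygen nucleophile adds at the remote carbon C8a, which is the regiochemistry needed.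
- Against: A7 is a hexasubstituted benzene, so the ring A problem is only moved and an ortho-silyl triflate must be added to it. The aryne sits next to the allylic CH2 of the C8 prenyl group, which invites an intramolecular ene reaction. The enol A8 can also react through carbon.
- Comparison: this alternative is stronger for ring C (one step against several). The chosen strategy solves what it leaves open, namely the construction of ring A with all substituents and oxygen states differentiated.

Key step: step 8

## Route

Step 1
Reactants: 1 methyl acetoacetate; 2 (R)-2-isopropyloxirane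
Product: 3 methyl (6S)-6-hydroxy-7-methyl-3-oxooctanoate
Conditions: NaH, THF, 0 °C; n-BuLi, 0 °C; then 2, 0 °C → rt; aq. NH4Cl
Reagents that add atoms: none
Why: Weiler dianion alkylation: the γ-carbanion of the acetoacetate dianion opens the epoxide by SN2 attack at the unsubstituted carbon, so the stereocenter is not a reacting centre and keeps the arrangement of 2; the descriptor changes from R to S only because the ranking of the neighbours changes.

Step 2
Reactants: 3 methyl (6S)-6-hydroxy-7-methyl-3-oxooctanoate
Product: 4 methyl (6S)-6-(tert-butyldimethylsilyloxy)-7-methyl-3-oxooctanoate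
Conditions: TBSCl, imidazole, DMF, rt
Reagents that add atoms: tert-butyldimethylsilyl chloride, CC(C)(C)[Si](C)(C)Cl
Why: Standard silylation of a secondary alcohol; it is done at once because the γ-hydroxy ketone 3 can close to a five-membered hemiketal and lose water.

Step 3
Reactants: 4 methyl (6S)-6-(tert-butyldimethylsilyloxy)-7-methyl-3-oxooctanoate
Product: 5 methyl (2E,6S)-6-(tert-butyldimethylsilyloxy)-3-methoxy-7-methyloct-2-enoate
Conditions: KN(SiMe3)2, THF/DMPU, −78 °C; MeOTf, −78 → 0 °C
Reagents that add atoms: methyl trifluoromethanesulfonate, COS(=O)(=O)C(F)(F)F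
Why: O-alkylation of a dissociated potassium β-keto ester enolate by a hard methylating agent in a dipolar medium; the conditions are free of acid, so the silyl ether should survive, and the enol ether geometry does not matter for what follows.

Step 4
Reactants: 5 methyl (2E,6S)-6-(tert-butyldimethylsilyloxy)-3-methoxy-7-methyloct-2-enoate
Product: 6 (S)-6-(tert-butyldimethylsilyloxy)-1,3-dimethoxy-7-methyl-1-(trimethylsilyloxy)octa-1,3-diene
Conditions: LiN(iPr)2, THF, −78 °C; Me3SiCl, −78 °C → rt; pentane, filtration, no aqueous work-up
Reagents that add atoms: chlorotrimethylsilane, C[Si](C)(C)Cl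
Why: γ-Deprotonation of the β-methoxy enoate and O-silylation of the dienolate, the standard preparation of Brassard-type dienes; the carbinol carbon is not acidic and is untouched.

Step 5
Reactants: 7 diethyl malonate; 8 prenyl bromide (1-bromo-3-methylbut-2-ene)
Product: 9 diethyl 2-(3-methylbut-2-enyl)malonate
Conditions: NaOEt, EtOH, 0 °C → reflux (7 in excess)
Reagents that add atoms: none
Why: Malonic ester alkylation with a reactive allylic bromide; excess malonate keeps dialkylation low.

Step 6
Reactants: 9 diethyl 2-(3-methylbut-2-enyl)malonate
Product: 10 2-(3-methylbut-2-enyl)malonic acid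
Conditions: KOH, EtOH/H2O, rt; then aq. HCl, 0 °C
Reagents that add atoms: potassium hydroxide, [K+].[OH-]
Why: Saponification of both esters; cold acidification and no heating should avoid decarboxylation and hydration of the alkene.

Step 7
Reactants: 10 2-(3-methylbut-2-enyl)malonic acid
Product: 11 2-(3-methylbut-2-enyl)malonyl dichloride
Conditions: (COCl)2, DMF (cat.), CH2Cl2, 0 °C → rt; evaporation from toluene, used at once
Reagents that add atoms: oxalyl chloride, O=C(Cl)C(=O)Cl
Why: Acid chloride formation through the Vilsmeier-type chloroiminium catalyst at low temperature, conditions under which prenyl-bearing acids are routinely converted without addition of HCl to the alkene or ketene formation.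

Step 8
Reactants: 6 (S)-6-(tert-butyldimethylsilyloxy)-1,3-dimethoxy-7-methyl-1-(trimethylsilyloxy)octa-1,3-diene; 11 2-(3-methylbut-2-enyl)malonyl dichloride
Product: 13 methyl 2,4-dihydroxy-6-methoxy-3-(3-methylbut-2-enyl)-5-[(2S)-2-(tert-butyldimethylsilyloxy)-3-methylbutyl]benzoate, via acid chloride 12 (not isolated)
Conditions: 6 added slowly to 11 (1.1 equiv), CH2Cl2 (0.02 M), −78 → 0 °C; then Et3N (3 equiv), 0 °C → rt; aq. NH4Cl
Reagents that add atoms: none
Why: Proposed new method: the diene terminus (C4 of 6, the future C6) is the most nucleophilic carbon of a vinylogous silyl ketene acetal and should attack one of the two equivalent acyl chlorides of 11 without a catalyst, chloride taking up the trimethylsilyl group to give acid chloride 12 (C6–C7 bond). Triethylamine then takes HCl from 12 to give the extended enolate or the acylketene tautomer, the enoate α-carbon (future C4a) attacks the remaining acyl carbon (C4a–C8a bond), and loss of chloride and two enolizations deliver the aromatic ring. The closest known reaction types are terminal C-acylation of Brassard- and Chan-type silyloxydienes by acid chlorides, (3+3) cyclizations of such dienes with 1,3-dielectrophiles to salicylates, annulations of 1,3-dinucleophiles with malonyl dichlorides or chlorocarbonylketenes, and the closure of dienylketenes in Danheiser and Dötz benzannulations. Ring A closes by a 6-(enolexo)-exo-trig C-acylation or, seen from the acylketene, by a six-electron electrocyclization. No stereocenter is formed: the two sp3 carbons of 12 become aromatic, and the silyloxy carbinol is remote and cannot epimerize. The closure needs acylation at carbon and not at oxygen, which is secured because every oxygen nucleophile of 12 would have to close a four- or eight-membered ring. The first acylation needs no regiocontrol because 11 is symmetric, and attack through C2 of the diene followed by closure through C4 leads to the same ring. The methyl group already on the C5 oxygen ensures that only O7 and O8a emerge as free phenols; inverse addition at high dilution is meant to suppress 2:1 adducts and ketene dimers.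

Step 9
Reactants: 13 methyl 2,4-dihydroxy-6-methoxy-3-(3-methylbut-2-enyl)-5-[(2S)-2-(tert-butyldimethylsilyloxy)-3-methylbutyl]benzoate
Product: 14 methyl 5-[(2S)-2-(tert-butyldimethylsilyloxy)-3-methylbutyl]-6-methoxy-2,4-bis(methoxymethoxy)-3-(3-methylbut-2-enyl)benzoate
Conditions: NaH, DMF, 0 °C; MOMCl, 0 °C → rt
Reagents that add atoms: chloromethyl methyl ether, COCCl
Why: Williamson-type acetal formation on both sodium phenoxides; the strong base overcomes the hydrogen bond of the hydroxyl next to the ester and the small electrophile tolerates the flanking substituents.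

Step 10
Reactants: 14 methyl 5-[(2S)-2-(tert-butyldimethylsilyloxy)-3-methylbutyl]-6-methoxy-2,4-bis(methoxymethoxy)-3-(3-methylbut-2-enyl)benzoate
Product: 15 {5-[(2S)-2-(tert-butyldimethylsilyloxy)-3-methylbutyl]-6-methoxy-2,4-bis(methoxymethoxy)-3-(3-methylbut-2-enyl)phenyl}methanol
Conditions: LiAlH4, THF, 0 °C → rt; aq. NaOH work-up
Reagents that add atoms: none
Why: Hydride reduction of a di-ortho-substituted benzoate, which a small hydride reaches where carbon nucleophiles do not; with both phenols masked the electron-rich benzyl alcohol cannot form an ortho-quinone methide.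

Step 11
Reactants: 15 {5-[(2S)-2-(tert-butyldimethylsilyloxy)-3-methylbutyl]-6-methoxy-2,4-bis(methoxymethoxy)-3-(3-methylbut-2-enyl)phenyl}methanol
Product: 16 5-[(2S)-2-(tert-butyldimethylsilyloxy)-3-methylbutyl]-6-methoxy-2,4-bis(methoxymethoxy)-3-(3-methylbut-2-enyl)benzaldehyde
Conditions: MnO2, CH2Cl2, rt
Reagents that add atoms: none
Why: Selective oxidation of a benzylic alcohol under neutral heterogeneous conditions that leave the prenyl alkene, the acetals and the silyl ether alone.

Step 12
Reactants: 17 4-hydroxybenzaldehyde
Product: 18 4-(methoxymethoxy)benzaldehyde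
Conditions: MOMCl, iPr2NEt, CH2Cl2, 0 °C → rt
Reagents that add atoms: chloromethyl methyl ether, COCCl
Why: Standard phenol protection as the methoxymethyl ether.

Step 13
Reactants: 18 4-(methoxymethoxy)benzaldehyde
Product: 19 [4-(methoxymethoxy)phenyl]methanol
Conditions: NaBH4, MeOH, 0 °C
Reagents that add atoms: none
Why: Borohydride reduction of an aryl aldehyde.

Step 14
Reactants: 19 [4-(methoxymethoxy)phenyl]methanol
Product: 20 1-(chloromethyl)-4-(methoxymethoxy)benzene
Conditions: MsCl, Et3N, CH2Cl2, 0 °C → rt; used fresh
Reagents that add atoms: methanesulfonyl chloride, CS(=O)(=O)Cl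
Why: The mesylate of an electron-rich benzylic alcohol is displaced in the flask by the chloride that is released, giving the benzyl chloride under basic conditions that keep the acetal.

Step 15
Reactants: 20 1-(chloromethyl)-4-(methoxymethoxy)benzene; 16 5-[(2S)-2-(tert-butyldimethylsilyloxy)-3-methylbutyl]-6-methoxy-2,4-bis(methoxymethoxy)-3-(3-methylbut-2-enyl)benzaldehyde
Product: 22 1-{5-[(2S)-2-(tert-butyldimethylsilyloxy)-3-methylbutyl]-6-methoxy-2,4-bis(methoxymethoxy)-3-(3-methylbut-2-enyl)phenyl}-2-[4-(methoxymethoxy)phenyl]ethan-1-ol (both carbinol epimers), via Grignard reagent 21 (not isolated)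
Conditions: 20, Mg, THF (dilute), 0 °C; then 16, THF, −78 → 0 °C; aq. NH4Cl
Reagents that add atoms: none
Why: Grignard addition of a benzylic organomagnesium to an aldehyde, which forms the C3–C4 bond; the new carbinol centre is not controlled because it is oxidized in the next step.

Step 16
Reactants: 22 1-{5-[(2S)-2-(tert-butyldimethylsilyloxy)-3-methylbutyl]-6-methoxy-2,4-bis(methoxymethoxy)-3-(3-methylbut-2-enyl)phenyl}-2-[4-(methoxymethoxy)phenyl]ethan-1-ol
Product: 23 1-{5-[(2S)-2-(tert-butyldimethylsilyloxy)-3-methylbutyl]-6-methoxy-2,4-bis(methoxymethoxy)-3-(3-methylbut-2-enyl)phenyl}-2-[4-(methoxymethoxy)phenyl]ethan-1-one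
Conditions: Dess–Martin periodinane, NaHCO3, CH2Cl2, 0 °C → rt
Reagents that add atoms: none
Why: Buffered Dess–Martin oxidation of a secondary alcohol to the aryl benzyl ketone; the buffer should prevent acid-induced loss of water to a stilbene.

Step 17
Reactants: 23 1-{5-[(2S)-2-(tert-butyldimethylsilyloxy)-3-methylbutyl]-6-methoxy-2,4-bis(methoxymethoxy)-3-(3-methylbut-2-enyl)phenyl}-2-[4-(methoxymethoxy)phenyl]ethan-1-one
Product: 25 7-hydroxy-6-[(2S)-2-hydroxy-3-methylbutyl]-3-(4-hydroxyphenyl)-5-methoxy-8-(3-methylbut-2-enyl)-4H-chromen-4-one, via enaminone 24 (not isolated)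
Conditions: Me2NCH(OMe)2, toluene, 90 °C; evaporate; 1.25 M HCl in MeOH, rt → 40 °C
Reagents that add atoms: N,N-dimethylformamide dimethyl acetal, COC(OC)N(C)C
Why: Condensation of the formamide acetal at the doubly activated methylene gives enaminone 24 and supplies C2; methanolic acid then cleaves the three aryl acetals and the silyl ether, and the O8a phenol, the only hydroxyl ortho to the carbonyl because O5 is methylated, adds to the protonated enaminone and expels dimethylamine to close ring C, as in the isoflavone synthesis from 2-hydroxyphenyl benzyl ketones.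

## Compound list

1 | methyl acetoacetate | COC(=O)CC(C)=O | starting material
2 | (R)-2-isopropyloxirane | CC(C)[C@@H]1CO1 | starting material
3 | methyl (6S)-6-hydroxy-7-methyl-3-oxooctanoate | COC(=O)CC(=O)CC[C@H](O)C(C)C | intermediate
4 | methyl (6S)-6-(tert-butyldimethylsilyloxy)-7-methyl-3-oxooctanoate | COC(=O)CC(=O)CC[C@H](O[Si](C)(C)C(C)(C)C)C(C)C | intermediate
5 | methyl (2E,6S)-6-(tert-butyldimethylsilyloxy)-3-methoxy-7-methyloct-2-enoate | COC(=O)/C=C(/OC)CC[C@H](O[Si](C)(C)C(C)(C)C)C(C)C | intermediate
6 | (S)-6-(tert-butyldimethylsilyloxy)-1,3-dimethoxy-7-methyl-1-(trimethylsilyloxy)octa-1,3-diene | COC(O[Si](C)(C)C)=CC(OC)=CC[C@H](O[Si](C)(C)C(C)(C)C)C(C)C | intermediate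
7 | diethyl malonate | CCOC(=O)CC(=O)OCC | starting material
8 | prenyl bromide (1-bromo-3-methylbut-2-ene) | CC(C)=CCBr | starting material
9 | diethyl 2-(3-methylbut-2-enyl)malonate | CCOC(=O)C(CC=C(C)C)C(=O)OCC | intermediate
10 | 2-(3-methylbut-2-enyl)malonic acid | OC(=O)C(CC=C(C)C)C(=O)O | intermediate
11 | 2-(3-methylbut-2-enyl)malonyl dichloride | O=C(Cl)C(CC=C(C)C)C(=O)Cl | intermediate
12 | methyl 7-chloro-3-methoxy-6-(3-methylbut-2-enyl)-5,7-dioxo-4-[(2S)-2-(tert-butyldimethylsilyloxy)-3-methylbutyl]hept-2-enoate (mixture at C4 and C6) | COC(=O)C=C(OC)C(C[C@H](O[Si](C)(C)C(C)(C)C)C(C)C)C(=O)C(CC=C(C)C)C(Cl)=O | intermediate (not isolated)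
13 | methyl 2,4-dihydroxy-6-methoxy-3-(3-methylbut-2-enyl)-5-[(2S)-2-(tert-butyldimethylsilyloxy)-3-methylbutyl]benzoate | COC(=O)c1c(OC)c(C[C@H](O[Si](C)(C)C(C)(C)C)C(C)C)c(O)c(CC=C(C)C)c1O | intermediate
14 | methyl 5-[(2S)-2-(tert-butyldimethylsilyloxy)-3-methylbutyl]-6-methoxy-2,4-bis(methoxymethoxy)-3-(3-methylbut-2-enyl)benzoate | COC(=O)c1c(OC)c(C[C@H](O[Si](C)(C)C(C)(C)C)C(C)C)c(OCOC)c(CC=C(C)C)c1OCOC | intermediate
15 | {5-[(2S)-2-(tert-butyldimethylsilyloxy)-3-methylbutyl]-6-methoxy-2,4-bis(methoxymethoxy)-3-(3-methylbut-2-enyl)phenyl}methanol | OCc1c(OC)c(C[C@H](O[Si](C)(C)C(C)(C)C)C(C)C)c(OCOC)c(CC=C(C)C)c1OCOC | intermediate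
16 | 5-[(2S)-2-(tert-butyldimethylsilyloxy)-3-methylbutyl]-6-methoxy-2,4-bis(methoxymethoxy)-3-(3-methylbut-2-enyl)benzaldehyde | O=Cc1c(OC)c(C[C@H](O[Si](C)(C)C(C)(C)C)C(C)C)c(OCOC)c(CC=C(C)C)c1OCOC | intermediate
17 | 4-hydroxybenzaldehyde | O=Cc1ccc(O)cc1 | starting material
18 | 4-(methoxymethoxy)benzaldehyde | COCOc1ccc(C=O)cc1 | intermediate
19 | [4-(methoxymethoxy)phenyl]methanol | COCOc1ccc(CO)cc1 | intermediate
20 | 1-(chloromethyl)-4-(methoxymethoxy)benzene | COCOc1ccc(CCl)cc1 | intermediate
21 | 4-(methoxymethoxy)benzylmagnesium chloride | COCOc1ccc(C[Mg]Cl)cc1 | intermediate (not isolated)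
22 | 1-{5-[(2S)-2-(tert-butyldimethylsilyloxy)-3-methylbutyl]-6-methoxy-2,4-bis(methoxymethoxy)-3-(3-methylbut-2-enyl)phenyl}-2-[4-(methoxymethoxy)phenyl]ethan-1-ol (both carbinol epimers) | COCOc1ccc(CC(O)c2c(OC)c(C[C@H](O[Si](C)(C)C(C)(C)C)C(C)C)c(OCOC)c(CC=C(C)C)c2OCOC)cc1 | intermediate
23 | 1-{5-[(2S)-2-(tert-butyldimethylsilyloxy)-3-methylbutyl]-6-methoxy-2,4-bis(methoxymethoxy)-3-(3-methylbut-2-enyl)phenyl}-2-[4-(methoxymethoxy)phenyl]ethan-1-one | COCOc1ccc(CC(=O)c2c(OC)c(C[C@H](O[Si](C)(C)C(C)(C)C)C(C)C)c(OCOC)c(CC=C(C)C)c2OCOC)cc1 | intermediate
24 | 3-(dimethylamino)-1-{5-[(2S)-2-(tert-butyldimethylsilyloxy)-3-methylbutyl]-6-methoxy-2,4-bis(methoxymethoxy)-3-(3-methylbut-2-enyl)phenyl}-2-[4-(methoxymethoxy)phenyl]prop-2-en-1-one | CN(C)C=C(C(=O)c1c(OC)c(C[C@H](O[Si](C)(C)C(C)(C)C)C(C)C)c(OCOC)c(CC=C(C)C)c1OCOC)c1ccc(OCOC)cc1 | intermediate (not isolated)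
25 | 7-hydroxy-6-[(2S)-2-hydroxy-3-methylbutyl]-3-(4-hydroxyphenyl)-5-methoxy-8-(3-methylbut-2-enyl)-4H-chromen-4-one | COc1c(C[C@H](O)C(C)C)c(O)c(CC=C(C)C)c2occ(-c3ccc(O)cc3)c(=O)c12 | target

## Step count and risks

Total step count: 17. Longest linear sequence: 11 steps (steps 1, 2, 3, 4, 8, 9, 10, 11, 15, 16, 17).

Least certain steps:

Step 8 (key step, new method). Two things may go wrong. The first acylation may run past the 1:1 stage, giving two dienes on one malonyl unit or ketene-derived oligomers. The ring closure may also be too slow, because the methoxy enoate carbon is a weak nucleophile, so that acid chloride 12 is consumed by intermolecular acylation or by hydrolysis on work-up. The fallback separates the two bond formations and uses known reaction types: terminal C-acylation of a silyloxydiene by a simple acid chloride, then a base-induced Claisen-type cyclization of a 3,5-dioxygenated diester, as in biomimetic acylphloroglucinol syntheses. It sets out from 9 and 6 and comes back at 13. Half-saponification of 9 with one equivalent of KOH in EtOH would give 2-(ethoxycarbonyl)-5-methylhex-4-enoic acid F1. Oxalyl chloride would turn this into ethyl 2-(chlorocarbonyl)-5-methylhex-4-enoate F2. Acylation of diene 6 at its terminus by F2 in CH2Cl2 would give the open-chain 7-ethyl 1-methyl 4-[(2S)-2-(tert-butyldimethylsilyloxy)-3-methylbutyl]-3-methoxy-6-(3-methylbut-2-enyl)-5-oxohept-2-enedioate F3. NaOMe in MeOH, or Mg(OMe)2, would then close C2 of the enoate onto the ethyl ester with loss of ethanol, and aromatization returns to 13. The competing closure of the malonate carbon onto the methyl ester gives a non-aromatizable dione and is reversible, so the aromatic product should be the sink.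

Step 3. Methylation at C2 of the enolate in place of oxygen would give a 2-methyl keto ester, and any of it carried forward would later put a methyl group on C4a. The fallback makes the enol ether by conjugate addition and bypasses steps 1 and 2 as well, so it also covers a sluggish epoxide opening in step 1. It sets out from 2 and comes back at 5. Propargylmagnesium bromide would open 2 at the unsubstituted carbon to give (3S)-2-methylhept-6-yn-3-ol F4. Silylation with TBSCl and imidazole gives tert-butyldimethyl{[(3S)-2-methylhept-6-yn-3-yl]oxy}silane F5. Deprotonation with n-BuLi and trapping with methyl chloroformate gives methyl (6S)-6-(tert-butyldimethylsilyloxy)-7-methyloct-2-ynoate F6. Addition of NaOMe in MeOH across the ynoate then gives 5.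

Step 15. Formation of the electron-rich benzylic Grignard reagent 21 may be accompanied by Wurtz coupling of 20, and the hindered aldehyde may then be reduced or left unreacted. The fallback builds the same ketone by ketone arylation; it sets out from 16 and comes back at 23, replacing steps 15 and 16. MeMgBr would add to 16 to give 1-{5-[(2S)-2-(tert-butyldimethylsilyloxy)-3-methylbutyl]-6-methoxy-2,4-bis(methoxymethoxy)-3-(3-methylbut-2-enyl)phenyl}ethan-1-ol F7. Dess–Martin oxidation gives the corresponding methyl ketone, 1-{5-[(2S)-2-(tert-butyldimethylsilyloxy)-3-methylbutyl]-6-methoxy-2,4-bis(methoxymethoxy)-3-(3-methylbut-2-enyl)phenyl}ethan-1-one F8. Palladium-catalysed α-arylation of F8 with 1-bromo-4-(methoxymethoxy)benzene F9 (Pd2(dba)3, Xantphos, NaOt-Bu, toluene, 80 °C) would give 23.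

Step 17. During the time needed to cleave three aryl acetals in methanolic acid, the C7 hydroxyl or methanol may add to the protonated prenyl alkene (chroman or methyl ether formation), and the enaminone may hydrolyse and lose its formyl carbon before O8a is free. The fallback removes the acetals by Lewis acid and thiol transacetalization and the silyl ether by fluoride; it sets out from 24 and comes back at 25. Treatment of 24 with ZnBr2 and n-PrSH in CH2Cl2 at 0 °C would free the phenols, and the O8a phenol closes onto the enaminone to give 6-[(2S)-2-(tert-butyldimethylsilyloxy)-3-methylbutyl]-7-hydroxy-3-(4-hydroxyphenyl)-5-methoxy-8-(3-methylbut-2-enyl)-4H-chromen-4-one F10. HF·pyridine in THF then removes the silyl group to give 25.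

## Further compounds

F1 | step 8 | 2-(ethoxycarbonyl)-5-methylhex-4-enoic acid | CCOC(=O)C(CC=C(C)C)C(=O)O
F2 | step 8 | ethyl 2-(chlorocarbonyl)-5-methylhex-4-enoate | CCOC(=O)C(CC=C(C)C)C(Cl)=O
F3 | step 8 | 7-ethyl 1-methyl 4-[(2S)-2-(tert-butyldimethylsilyloxy)-3-methylbutyl]-3-methoxy-6-(3-methylbut-2-enyl)-5-oxohept-2-enedioate | CCOC(=O)C(CC=C(C)C)C(=O)C(C[C@H](O[Si](C)(C)C(C)(C)C)C(C)C)C(OC)=CC(=O)OC
F4 | step 3 | (3S)-2-methylhept-6-yn-3-ol | C#CCC[C@H](O)C(C)C
F5 | step 3 | tert-butyldimethyl{[(3S)-2-methylhept-6-yn-3-yl]oxy}silane | C#CCC[C@H](O[Si](C)(C)C(C)(C)C)C(C)C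
F6 | step 3 | methyl (6S)-6-(tert-butyldimethylsilyloxy)-7-methyloct-2-ynoate | COC(=O)C#CCC[C@H](O[Si](C)(C)C(C)(C)C)C(C)C
F7 | step 15 | 1-{5-[(2S)-2-(tert-butyldimethylsilyloxy)-3-methylbutyl]-6-methoxy-2,4-bis(methoxymethoxy)-3-(3-methylbut-2-enyl)phenyl}ethan-1-ol | CC(O)c1c(OC)c(C[C@H](O[Si](C)(C)C(C)(C)C)C(C)C)c(OCOC)c(CC=C(C)C)c1OCOC
F8 | step 15 | 1-{5-[(2S)-2-(tert-butyldimethylsilyloxy)-3-methylbutyl]-6-methoxy-2,4-bis(methoxymethoxy)-3-(3-methylbut-2-enyl)phenyl}ethan-1-one | CC(=O)c1c(OC)c(C[C@H](O[Si](C)(C)C(C)(C)C)C(C)C)c(OCOC)c(CC=C(C)C)c1OCOC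
F9 | step 15 | 1-bromo-4-(methoxymethoxy)benzene | COCOc1ccc(Br)cc1
F10 | step 17 | 6-[(2S)-2-(tert-butyldimethylsilyloxy)-3-methylbutyl]-7-hydroxy-3-(4-hydroxyphenyl)-5-methoxy-8-(3-methylbut-2-enyl)-4H-chromen-4-one | COc1c(C[C@H](O[Si](C)(C)C(C)(C)C)C(C)C)c(O)c(CC=C(C)C)c2occ(-c3ccc(O)cc3)c(=O)c12
A1 | alternative 1 | cyclic dimethylsiloxane (six-membered 1,2-oxasilinane fused at C5–C6, isopropyl on the (S)-configured silicon-bearing carbon) of 7-(methoxymethoxy)-3-[4-(methoxymethoxy)phenyl]-8-(3-methylbut-2-enyl)-4H-chromen-4-one | C[Si]1(C)Oc2c(C[C@H]1C(C)C)c(OCOC)c(CC=C(C)C)c3occ(-c4ccc(OCOC)cc4)c(=O)c23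
A2 | alternative 1 | 5-(dimethylsilyloxy)-7-(methoxymethoxy)-3-[4-(methoxymethoxy)phenyl]-6,8-bis(3-methylbut-2-enyl)-4H-chromen-4-one | C[SiH](C)Oc1c(CC=C(C)C)c(OCOC)c(CC=C(C)C)c2occ(-c3ccc(OCOC)cc3)c(=O)c12
A3 | alternative 2 | 6-[(2S)-2-(tert-butyldimethylsilyloxy)-3-methylbutyl]-3-[4-(tert-butyldimethylsilyloxy)phenyl]-5-hydroxy-8-(3-methylbut-2-enyl)-7-(triisopropylsilyloxy)-4H-chromen-4-one | Oc1c(C[C@H](O[Si](C)(C)C(C)(C)C)C(C)C)c(O[Si](C(C)C)(C(C)C)C(C)C)c(CC=C(C)C)c2occ(-c3ccc(O[Si](C)(C)C(C)(C)C)cc3)c(=O)c12
A4 | alternative 2 | 2-(2-diazo-5-methylhex-4-enoyl)-5-[4-(tert-butyldimethylsilyloxy)phenyl]-4H-pyran-4-one | CC(C)=CCC(=[N+]=[N-])C(=O)c1cc(=O)c(-c2ccc(O[Si](C)(C)C(C)(C)C)cc2)co1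
A5 | alternative 2 | tert-butyldimethyl{[(3S)-2-methyl-6-(triisopropylsilyloxy)hex-5-yn-3-yl]oxy}silane | CC(C)[Si](OC#CC[C@H](O[Si](C)(C)C(C)(C)C)C(C)C)(C(C)C)C(C)C
A6 | alternative 3 | 5-methoxy-7-(methoxymethoxy)-6-[(2S)-2-(methoxymethoxy)-3-methylbutyl]-3-[4-(methoxymethoxy)phenyl]-8-(3-methylbut-2-enyl)-4H-chromen-4-one | COc1c(C[C@H](OCOC)C(C)C)c(OCOC)c(CC=C(C)C)c2occ(-c3ccc(OCOC)cc3)c(=O)c12
A7 | alternative 3 | 3-methoxy-5-(methoxymethoxy)-4-[(2S)-2-(methoxymethoxy)-3-methylbutyl]-6-(3-methylbut-2-enyl)-2-(trimethylsilyl)phenyl trifluoromethanesulfonate | COc1c([Si](C)(C)C)c(OS(=O)(=O)C(F)(F)F)c(CC=C(C)C)c(OCOC)c1C[C@H](OCOC)C(C)C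
A8 | alternative 3 | methyl 3-hydroxy-2-[4-(methoxymethoxy)phenyl]prop-2-enoate | COCOc1ccc(C(=CO)C(=O)OC)cc1
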